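The runs are simulated on assumed constants.

At 8.0 d I must say what stands in the ash flask, yet its readings stop at 5.00 d, and they give target and nothing else.

in all of them: starting material 0.20 M
- ash: partner 0.40 M; second substrate 0.20 M; third substrate 0.20 M; temperature 110 °C; the very flask that is asked about, followed so far
- cedar: partner 0.40 M; second substrate 0.20 M; third substrate 0.20 M; temperature 116 °C; run made earlier
- flask: partner 0.400 M; second substrate 0.200 M; third substrate 0.200 M; temperature 110 °C; time 8.0 d

- ash (time / d: target / %): 1.04: 41.6; 2.08: 45.0; 3.00: 43.2; 4.00: 41.5; 5.00: 40.1
- cedar (time / d: target / %): 1.04: 42.6; 2.08: 41.3; 3.00: 38.2; 4.00: 34.1; 5.00: 30.1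

(readings scatter by 1 percentage point)

- Sunday's: change nothing and wait 4.0 d more
- Friday's: at 8.0 d raise the temperature by 15 K, then wait 4.0 d
- Saturday's: at 8.0 d add partner, 50.0 % of the amount charged, then wait 4.0 d
- Monday's: at 8.0 d take out 90 % of the target then present, then wait 4.0 d

- target taken out counts as made
- the numbers in the tables scatter with a standard deviation of 1 percentage point
- additions bring no volume worth counting

1. target, in percent of the starting material first charged, at 8.0 d
2. the remedy with the largest gain of target, or "none" below 2 percentage points (Sunday's / Friday's / Saturday's / Monday's / none)
3. target present, with what was taken out counted in, in percent of the starting material first charged, after Sunday's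
4. target present, with what was taken out counted in, in percent of the starting material first charged, after Monday's

The ash readings of target stop rising near 2.08 d, and they cannot tell me which charge stopped the rise, so I count charges, supposing that the second and third substrates also take partner one for one. Partner charged over the three substrates charged together gives 0.667, the partner cover. Below one, partner is the limiting reagent, and 0.200 M of substrate must stay unconverted, whichever substrate is fastest.

Two extreme versions can be solved in the head. If starting material takes partner before the others, target reaches 100 %. If the other two go first, they take 0.400 M, which leaves 0 M of partner for starting material, and no target forms. An even race converts 66.7 % of each substrate, but the ash reading of 45.0 % lies lower, so I expect starting material still standing, not consumed.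

That reading puts 22.5 % of the partner into target. Saturday's lifts the cover to 1.00, and at that share its dose makes about 22 percentage points of new target before any loss. I choose Saturday's.

The forecast gives 35.5 % now, 30.5 % after Sunday's and 35 % after Monday's, and it names Monday's, holding that “extra partner has almost nothing left to convert”. On the choice of remedy we part.

The flask gives 34.3 % at 8.0 d, 27.1 % after Sunday's and 33.8 % after Monday's. The best remedy is Saturday's, with a gain of 20 points, against −0.49 points for Monday's.

    starting material + partner → target (k = 4.21 × 10⁻⁵ L mol⁻¹ s⁻¹, Ea = 75.0 kJ mol⁻¹)
    second substrate + partner → second product (k = 7.40 × 10⁻⁵ L mol⁻¹ s⁻¹, Ea = 103 kJ mol⁻¹)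
    third substrate + partner → third product (k = 7.11 × 10⁻⁵ L mol⁻¹ s⁻¹, Ea = 91.0 kJ mol⁻¹)
    target ⇌ isomer of the product (K = 17.0, k = 7.09 × 10⁻⁷ s⁻¹, Ea = 130 kJ mol⁻¹, ΔH = −16.0 kJ mol⁻¹)
    (constants at 110 °C)

At 8.00 d the ash flask keeps 0.00990 % of its partner and 46.5 % of its starting material, and the substrates still standing add up to 0.200 M, the 0.200 M that a cover of 0.667 demands. Saturday's gain rests in part on the conversions of second substrate and of third substrate with partner: in the run without the second conversion the gain is −3.6 points, and in the run without the third it is −3.4 points, against 20 points in the flask as it stands.

With 1.0 M of partner the cover is 1.67, so no substrate need remain and 40.0 % of the partner stays over. That neighbour ends with 0 % starting material, 40.0 % of its partner and 63.5 % target.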